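**Retrosynthetic overview**
1. Target 21 is a C19 chain with one tetrahydrofuran ring (O, C6, C7, C8, C9) and a C7 stearate. The last disconnection is C10–C11: chelation-controlled addition of non-8-enylmagnesium bromide to the C10 aldehyde 18, with the stearate already on C7 so that no protecting-group exchange is needed.
2. The C7 carbinol comes from L-Selectride reduction of furan-3-one 12 (2,3-cis), and the pentyl chain from hydrogenation of its pent-2-enyl group.
3. The strategy rests on C6: it carries the ring oxygen and a carbon chain, lies next to oxygenated C7 and is trans to C9 across the ring. O–C6 and C6–C5 are therefore made together, by capture of a copper carbenoid at C6 by the C9 ether oxygen and [2,3]-shift of the oxonium ylide (10 → 12), which is the only ring-forming event.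
4. Diazoketone 10 comes from (R)-3-hydroxy-γ-butyrolactone 3 (source of C9) by branch-selective Ir-catalysed etherification with a pent-2-enyl carbonate, lactone opening/silylation, and mixed anhydride/diazomethane. An acid/imidate alkylation is avoided because the unsymmetrical 1-ethylallyl cation could also be trapped at its primary terminus.

Key step: step 5

Assumption: compounds 5–11 are carried as mixtures of epimers at the pent-1-en-3-yl carbinol carbon, which is destroyed in step 5; positions are given in the C1–C19 chain numbering of the target.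

**Step 1**
Reactants: 1 (E)-pent-2-en-1-ol
Product: 2 tert-butyl (E)-pent-2-en-1-yl carbonate
Conditions: Boc2O, Bu4NHSO4 (cat.), aq. NaOH, CH2Cl2, 0 °C → rt
Reagents that add atoms: di-tert-butyl dicarbonate, CC(C)(C)OC(=O)OC(=O)OC(C)(C)C
Why: Alkoxycarbonylation of a primary allylic alcohol under phase-transfer conditions gives the tert-butyl carbonate, whose tert-butoxide leaving group will not compete as a nucleophile in step 2; no stereocentre is involved.

**Step 2**
Reactants: 3 (R)-3-hydroxy-γ-butyrolactone; 2 tert-butyl (E)-pent-2-en-1-yl carbonate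
Product: 5 (4R)-4-(pent-1-en-3-yloxy)dihydrofuran-2(3H)-one (mixture of ether epimers), via zinc lactone alkoxide 4 (not isolated)
Conditions: Et2Zn (0.5 equiv), THF, 0 °C → rt; then 2 (1.3 equiv), [Ir(cod)Cl]2 (2.5 mol %), Feringa-type phosphoramidite (5 mol %, racemic suffices, pre-activated with n-PrNH2), THF, rt
Reagents that add atoms: none
Why: Iridium-catalysed allylic substitution (branch-selective allylic etherification of a zinc alkoxide) attacks the Ir–allyl at its substituted terminus, so the 1-ethylallyl ether should form without allylic transposition; the weakly basic zinc alkoxide should leave the β-oxygenated lactone intact, the C–O bond at the lactone stereocentre is untouched (R retained), and the new ether carbinol centre may form as either epimer.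

**Step 3**
Reactants: 5 (4R)-4-(pent-1-en-3-yloxy)dihydrofuran-2(3H)-one
Product: 8 (3R)-4-[(tert-butyldiphenylsilyl)oxy]-3-(pent-1-en-3-yloxy)butanoic acid, via lithium hydroxy carboxylate 6 (not isolated), via bis-silylated ester 7 (not isolated)
Conditions: LiOH (1.05 equiv), THF/H2O, 0 °C → rt, concentrate; TBDPSCl (2.2 equiv), imidazole, DMF, rt; then AcOH/THF/H2O, rt
Reagents that add atoms: lithium hydroxide, [Li+].[OH-]; tert-butyl(chloro)diphenylsilane, CC(C)(C)[Si](Cl)(c1ccccc1)c1ccccc1
Why: Saponification opens the lactone by acyl–oxygen cleavage to a hydroxy carboxylate that cannot relactonise as its salt and resists E1cB loss of the β-alkoxy group; exhaustive silylation and selective hydrolysis of the labile silyl ester then leave the primary TBDPS ether and the free acid with the stereocentre unaffected.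

**Step 4**
Reactants: 8 (3R)-4-[(tert-butyldiphenylsilyl)oxy]-3-(pent-1-en-3-yloxy)butanoic acid
Product: 10 (4R)-1-diazo-4-(pent-1-en-3-yloxy)-5-[(tert-butyldiphenylsilyl)oxy]pentan-2-one, via isobutyl carbonic mixed anhydride 9 (not isolated)
Conditions: i-BuOCOCl, Et3N, Et2O, −20 → 0 °C; filter; CH2N2 (excess), Et2O, 0 °C → rt
Reagents that add atoms: diazomethane, C=[N+]=[N-]
Why: Acylation of diazomethane by a mixed carbonic anhydride (first stage of an Arndt–Eistert sequence) gives the α-diazoketone under non-acidic conditions that spare the silyl ether and the allylic ether; the stereocentre is remote from the reacting carbonyl.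

**Step 5**
Reactants: 10 (4R)-1-diazo-4-(pent-1-en-3-yloxy)-5-[(tert-butyldiphenylsilyl)oxy]pentan-2-one
Product: 12 (2S,5R)-5-{[(tert-butyldiphenylsilyl)oxy]methyl}-2-[(2E)-pent-2-en-1-yl]dihydrofuran-3(2H)-one, via cyclic oxonium ylide 11 (not isolated)
Conditions: Cu(acac)2 (5 mol %), THF, reflux, slow addition of 10
Reagents that add atoms: none
Why: Cu(acac)2 decomposes the diazo group to an electrophilic copper carbenoid at C6, which is captured by a lone pair of the C9 ether oxygen five atoms away; this closes the only ring (O, C6, C7, C8, C9) as a five-membered cyclic oxonium ylide, by attack of oxygen on the exocyclic carbenoid carbon (5-exo in type). The ylide then undergoes a concerted suprafacial [2,3]-sigmatropic shift through a five-membered envelope transition state in which C6 bonds to the vinyl terminus (C6–C5) while the O–CH(Et) bond breaks, leaving a pent-2-enyl chain that should be mainly E. The closest known reaction type is the copper-catalysed tandem oxonium ylide formation/[2,3]-rearrangement of allyloxy diazoketones to trans-2,5-disubstituted dihydrofuran-3(2H)-ones. The new stereocentre C6 is controlled by C9: the O-allyl group of the ylide prefers to sit trans to the bulky CH2OTBDPS arm and is delivered to C6 on the face on which it sits, which should give the 2,5-trans (2S,5R) ketone. The step needs the ylide pathway to win over [1,2]-shift and C–H insertion, which the copper catalyst (rather than a Rh(II) carboxylate) and slow addition are chosen to favour, and it needs 2,5-trans selectivity, which the C9 substituent secures; the ether carbinol centre is erased and the alkene geometry becomes irrelevant in step 7.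

**Step 6**
Reactants: 12 (2S,5R)-5-{[(tert-butyldiphenylsilyl)oxy]methyl}-2-[(2E)-pent-2-en-1-yl]dihydrofuran-3(2H)-one
Product: 13 (2S,3S,5R)-5-{[(tert-butyldiphenylsilyl)oxy]methyl}-2-[(2E)-pent-2-en-1-yl]tetrahydrofuran-3-ol
Conditions: L-Selectride, THF, −78 °C; then H2O
Reagents that add atoms: none
Why: Substrate-controlled reduction with a bulky hydride, which should attack the C7 ketone from the face opposite the adjacent C6 side chain and so place the new hydroxyl cis to it (7S).

**Step 7**
Reactants: 13 (2S,3S,5R)-5-{[(tert-butyldiphenylsilyl)oxy]methyl}-2-[(2E)-pent-2-en-1-yl]tetrahydrofuran-3-ol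
Product: 14 (2S,3S,5R)-5-{[(tert-butyldiphenylsilyl)oxy]methyl}-2-pentyltetrahydrofuran-3-ol
Conditions: H2 (1 atm), 10% Pd/C, EtOAc, rt
Reagents that add atoms: none
Why: Heterogeneous catalytic hydrogenation saturates the isolated alkene to the pentyl chain without touching the silyl ether, the alcohol or any stereocentre, and it is placed before the terminal alkene of the target is introduced.

**Step 8**
Reactants: 14 (2S,3S,5R)-5-{[(tert-butyldiphenylsilyl)oxy]methyl}-2-pentyltetrahydrofuran-3-ol; 15 octadecanoyl chloride (stearoyl chloride)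
Product: 16 (2S,3S,5R)-5-{[(tert-butyldiphenylsilyl)oxy]methyl}-2-pentyltetrahydrofuran-3-yl octadecanoate
Conditions: 15, Et3N, DMAP (cat.), CH2Cl2, 0 °C → rt
Reagents that add atoms: none
Why: DMAP-catalysed acylation of the secondary alcohol installs the stearate with retention at C7, and the ester then serves as the C7 protecting group for the rest of the route.

**Step 9**
Reactants: 16 (2S,3S,5R)-5-{[(tert-butyldiphenylsilyl)oxy]methyl}-2-pentyltetrahydrofuran-3-yl octadecanoate
Product: 17 (2S,3S,5R)-5-(hydroxymethyl)-2-pentyltetrahydrofuran-3-yl octadecanoate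
Conditions: TBAF, AcOH, THF, rt
Reagents that add atoms: none
Why: Fluoride-mediated desilylation of the primary silyl ether; the acetic acid buffer keeps the medium non-basic so the stearate should be neither cleaved nor transferred, and the trans relation of the C7 oxygen and the C9 arm also disfavours acyl migration.

**Step 10**
Reactants: 17 (2S,3S,5R)-5-(hydroxymethyl)-2-pentyltetrahydrofuran-3-yl octadecanoate
Product: 18 (2S,3S,5R)-5-formyl-2-pentyltetrahydrofuran-3-yl octadecanoate
Conditions: Dess–Martin periodinane, CH2Cl2, 0 °C → rt; used crude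
Reagents that add atoms: none
Why: Dess–Martin oxidation converts the primary alcohol to the aldehyde under mild non-basic conditions that should not epimerise the α-alkoxy centre C9 or affect the ester.

**Step 11**
Reactants: 18 (2S,3S,5R)-5-formyl-2-pentyltetrahydrofuran-3-yl octadecanoate; 19 9-bromonon-1-ene
Product: 21 (2S,3S,5R)-5-[(1R)-1-hydroxydec-9-en-1-yl]-2-pentyltetrahydrofuran-3-yl octadecanoate, via non-8-enylmagnesium bromide 20 (not isolated)
Conditions: 19, Mg, Et2O, rt; 18, MgBr2·OEt2, CH2Cl2, −78 °C, then slow addition of the Grignard solution (1.2 equiv); H2O work-up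
Reagents that add atoms: none
Why: Grignard addition under Cram chelate control, in which Mg(II) bridges the aldehyde oxygen and the ring oxygen and the nucleophile attacks the carbonyl face on the side of the C9 hydrogen, which should give the (10R) threo carbinol; at −78 °C the aldehyde should react much faster than the hindered stearate.

**Compound list**
1 | (E)-pent-2-en-1-ol | CC/C=C/CO | starting material
2 | tert-butyl (E)-pent-2-en-1-yl carbonate | CC/C=C/COC(=O)OC(C)(C)C | intermediate
3 | (R)-3-hydroxy-γ-butyrolactone [(4R)-4-hydroxydihydrofuran-2(3H)-one] | O=C1C[C@@H](O)CO1 | starting material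
4 | zinc bis[(3R)-5-oxotetrahydrofuran-3-olate] | O=C1C[C@@H]([O-])CO1.O=C1C[C@@H]([O-])CO1.[Zn+2] | intermediate
5 | (4R)-4-(pent-1-en-3-yloxy)dihydrofuran-2(3H)-one | O=C1C[C@@H](OC(CC)C=C)CO1 | intermediate
6 | lithium (3R)-4-hydroxy-3-(pent-1-en-3-yloxy)butanoate | [Li+].[O-]C(=O)C[C@@H](OC(CC)C=C)CO | intermediate
7 | tert-butyldiphenylsilyl (3R)-4-[(tert-butyldiphenylsilyl)oxy]-3-(pent-1-en-3-yloxy)butanoate | CC(C)(C)[Si](c1ccccc1)(c1ccccc1)OC[C@H](OC(CC)C=C)CC(=O)O[Si](c1ccccc1)(c1ccccc1)C(C)(C)C | intermediate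
8 | (3R)-4-[(tert-butyldiphenylsilyl)oxy]-3-(pent-1-en-3-yloxy)butanoic acid | CC(C)(C)[Si](c1ccccc1)(c1ccccc1)OC[C@H](OC(CC)C=C)CC(=O)O | intermediate
9 | (3R)-4-[(tert-butyldiphenylsilyl)oxy]-3-(pent-1-en-3-yloxy)butanoic isobutyl carbonic anhydride | CC(C)(C)[Si](c1ccccc1)(c1ccccc1)OC[C@H](OC(CC)C=C)CC(=O)OC(=O)OCC(C)C | intermediate
10 | (4R)-1-diazo-4-(pent-1-en-3-yloxy)-5-[(tert-butyldiphenylsilyl)oxy]pentan-2-one | CC(C)(C)[Si](c1ccccc1)(c1ccccc1)OC[C@H](OC(CC)C=C)CC(=O)C=[N+]=[N-] | intermediate
11 | (5R)-5-{[(tert-butyldiphenylsilyl)oxy]methyl}-3-oxo-1-(pent-1-en-3-yl)tetrahydrofuran-1-ium-2-ide (cyclic oxonium ylide) | CC(C)(C)[Si](c1ccccc1)(c1ccccc1)OC[C@H]2CC(=O)[CH-][O+]2C(CC)C=C | intermediate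
12 | (2S,5R)-5-{[(tert-butyldiphenylsilyl)oxy]methyl}-2-[(2E)-pent-2-en-1-yl]dihydrofuran-3(2H)-one | CC(C)(C)[Si](c1ccccc1)(c1ccccc1)OC[C@H]2CC(=O)[C@H](C/C=C/CC)O2 | intermediate
13 | (2S,3S,5R)-5-{[(tert-butyldiphenylsilyl)oxy]methyl}-2-[(2E)-pent-2-en-1-yl]tetrahydrofuran-3-ol | CC(C)(C)[Si](c1ccccc1)(c1ccccc1)OC[C@H]2C[C@H](O)[C@H](C/C=C/CC)O2 | intermediate
14 | (2S,3S,5R)-5-{[(tert-butyldiphenylsilyl)oxy]methyl}-2-pentyltetrahydrofuran-3-ol | CC(C)(C)[Si](c1ccccc1)(c1ccccc1)OC[C@H]2C[C@H](O)[C@H](CCCCC)O2 | intermediate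
15 | octadecanoyl chloride (stearoyl chloride) | CCCCCCCCCCCCCCCCCC(=O)Cl | starting material
16 | (2S,3S,5R)-5-{[(tert-butyldiphenylsilyl)oxy]methyl}-2-pentyltetrahydrofuran-3-yl octadecanoate | CC(C)(C)[Si](c1ccccc1)(c1ccccc1)OC[C@H]2C[C@H](OC(=O)CCCCCCCCCCCCCCCCC)[C@H](CCCCC)O2 | intermediate
17 | (2S,3S,5R)-5-(hydroxymethyl)-2-pentyltetrahydrofuran-3-yl octadecanoate | OC[C@H]1C[C@H](OC(=O)CCCCCCCCCCCCCCCCC)[C@H](CCCCC)O1 | intermediate
18 | (2S,3S,5R)-5-formyl-2-pentyltetrahydrofuran-3-yl octadecanoate | O=C[C@H]1C[C@H](OC(=O)CCCCCCCCCCCCCCCCC)[C@H](CCCCC)O1 | intermediate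
19 | 9-bromonon-1-ene | C=CCCCCCCCBr | starting material
20 | non-8-enylmagnesium bromide | C=CCCCCCCC[Mg]Br | intermediate
21 | (2S,3S,5R)-5-[(1R)-1-hydroxydec-9-en-1-yl]-2-pentyltetrahydrofuran-3-yl octadecanoate [(6S,7S,9R,10R) in chain numbering] | C=CCCCCCCC[C@@H](O)[C@H]1C[C@H](OC(=O)CCCCCCCCCCCCCCCCC)[C@H](CCCCC)O1 | target

**Step count**
Total: 11 steps. Longest linear sequence: 11 steps (1 → 21; 10 steps from lactone 3).

**Steps most likely to fail**

1. Step 5 (key step). The carbenoid or ylide may divert into [1,2]-shift of the secondary allylic group, C–H insertion or carbene dimerisation, and the branched migrating group may erode the trans preference. The fallback takes the ethyl group out of the rearrangement; it sets out from 3 and returns at 12.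
 - Acid-catalysed O-allylation of 3 with allyl 2,2,2-trichloroacetimidate (TfOH cat., CH2Cl2/cyclohexane; the unsubstituted allyl cation has no regiochemical ambiguity) would give (4R)-4-(allyloxy)dihydrofuran-2(3H)-one F1.
 - LiOH opening would give lithium (3R)-3-(allyloxy)-4-hydroxybutanoate F2, silylation would give tert-butyldiphenylsilyl (3R)-3-(allyloxy)-4-[(tert-butyldiphenylsilyl)oxy]butanoate F3, and hydrolysis of its silyl ester would give (3R)-3-(allyloxy)-4-[(tert-butyldiphenylsilyl)oxy]butanoic acid F4.
 - Activation as (3R)-3-(allyloxy)-4-[(tert-butyldiphenylsilyl)oxy]butanoic isobutyl carbonic anhydride F5 and treatment with diazomethane would give (4R)-4-(allyloxy)-1-diazo-5-[(tert-butyldiphenylsilyl)oxy]pentan-2-one F6.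
 - Cu(acac)2 in refluxing THF should convert F6, through the (5R)-1-allyl-5-{[(tert-butyldiphenylsilyl)oxy]methyl}-3-oxotetrahydrofuran-1-ium-2-ide F7, into (2S,5R)-2-allyl-5-{[(tert-butyldiphenylsilyl)oxy]methyl}dihydrofuran-3(2H)-one F8.
 - Olefin cross-metathesis of F8 with excess (Z)-hex-3-ene (Grubbs second-generation catalyst, CH2Cl2, 40 °C) then leads back to 12. An E/Z mixture is acceptable because step 7 saturates the alkene.

2. Step 2. The allylic substitution may be sluggish or poorly branch-selective with a hindered, electron-poor secondary zinc alkoxide. The fallback is an acid-catalysed alkylation; it sets out from 3 and returns at 5.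
 - Pent-1-en-3-ol with Cl3CCN and catalytic DBU (CH2Cl2, 0 °C) would give pent-1-en-3-yl 2,2,2-trichloroacetimidate F9.
 - F9 is reacted with 3 under TfOH catalysis (CH2Cl2/cyclohexane, 0 °C), and the branched ether 5 is separated by chromatography from any transposed (E)-pent-2-enyl ether.

3. Step 11. The Grignard reagent may attack the stearate, or weak chelation may give poor facial selectivity at C10. The fallback sets C10 by reagent-controlled ketone reduction after an ester-tolerant C–C coupling; it sets out from 17 and returns at 21.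
 - Oxidation of 17 with TEMPO/PhI(OAc)2 (MeCN/H2O) would give (2R,4S,5S)-4-(octadecanoyloxy)-5-pentyltetrahydrofuran-2-carboxylic acid F10.
 - EtSH, DCC and catalytic DMAP would give S-ethyl (2R,4S,5S)-4-(octadecanoyloxy)-5-pentyltetrahydrofuran-2-carbothioate F11.
 - Fukuyama coupling of F11 with non-8-enylzinc bromide F12 (from 19, Zn, LiCl, THF), catalysed by PdCl2(PPh3)2, would give (2S,3S,5R)-5-(dec-9-enoyl)-2-pentyltetrahydrofuran-3-yl octadecanoate F13.
 - L-Selectride (THF, −78 °C) should then give 21, since polar Felkin–Anh attack anti to the ring C–O bond leads to the (10R) alcohol.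

**Further compounds**
F1 | step 5 | (4R)-4-(allyloxy)dihydrofuran-2(3H)-one | O=C1C[C@@H](OCC=C)CO1
F2 | step 5 | lithium (3R)-3-(allyloxy)-4-hydroxybutanoate | [Li+].[O-]C(=O)C[C@@H](OCC=C)CO
F3 | step 5 | tert-butyldiphenylsilyl (3R)-3-(allyloxy)-4-[(tert-butyldiphenylsilyl)oxy]butanoate | CC(C)(C)[Si](c1ccccc1)(c1ccccc1)OC[C@H](OCC=C)CC(=O)O[Si](c1ccccc1)(c1ccccc1)C(C)(C)C
F4 | step 5 | (3R)-3-(allyloxy)-4-[(tert-butyldiphenylsilyl)oxy]butanoic acid | CC(C)(C)[Si](c1ccccc1)(c1ccccc1)OC[C@H](OCC=C)CC(=O)O
F5 | step 5 | (3R)-3-(allyloxy)-4-[(tert-butyldiphenylsilyl)oxy]butanoic isobutyl carbonic anhydride | CC(C)(C)[Si](c1ccccc1)(c1ccccc1)OC[C@H](OCC=C)CC(=O)OC(=O)OCC(C)C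
F6 | step 5 | (4R)-4-(allyloxy)-1-diazo-5-[(tert-butyldiphenylsilyl)oxy]pentan-2-one | CC(C)(C)[Si](c1ccccc1)(c1ccccc1)OC[C@H](OCC=C)CC(=O)C=[N+]=[N-]
F7 | step 5 | (5R)-1-allyl-5-{[(tert-butyldiphenylsilyl)oxy]methyl}-3-oxotetrahydrofuran-1-ium-2-ide | CC(C)(C)[Si](c1ccccc1)(c1ccccc1)OC[C@H]2CC(=O)[CH-][O+]2CC=C
F8 | step 5 | (2S,5R)-2-allyl-5-{[(tert-butyldiphenylsilyl)oxy]methyl}dihydrofuran-3(2H)-one | CC(C)(C)[Si](c1ccccc1)(c1ccccc1)OC[C@H]2CC(=O)[C@H](CC=C)O2
F9 | step 2 | pent-1-en-3-yl 2,2,2-trichloroacetimidate | C=CC(CC)OC(=N)C(Cl)(Cl)Cl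
F10 | step 11 | (2R,4S,5S)-4-(octadecanoyloxy)-5-pentyltetrahydrofuran-2-carboxylic acid | OC(=O)[C@H]1C[C@H](OC(=O)CCCCCCCCCCCCCCCCC)[C@H](CCCCC)O1
F11 | step 11 | S-ethyl (2R,4S,5S)-4-(octadecanoyloxy)-5-pentyltetrahydrofuran-2-carbothioate | CCSC(=O)[C@H]1C[C@H](OC(=O)CCCCCCCCCCCCCCCCC)[C@H](CCCCC)O1
F12 | step 11 | non-8-enylzinc bromide | C=CCCCCCCC[Zn]Br
F13 | step 11 | (2S,3S,5R)-5-(dec-9-enoyl)-2-pentyltetrahydrofuran-3-yl octadecanoate | C=CCCCCCCCC(=O)[C@H]1C[C@H](OC(=O)CCCCCCCCCCCCCCCCC)[C@H](CCCCC)O1
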